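Abbreviations: MOM = methoxymethyl; prenyl = 3-methylbut-2-en-1-yl; TBS = tert-butyldimethylsilyl; Bpin = 4,4,5,5-tetramethyl-1,3,2-dioxaborolan-2-yl; flavonoid numbering (O1, C2, C3, C4, C4a, C5–C8, C8a; ring B primed).

**Compound numbers used throughout**

1 phloroglucinol · 2 3,5-bis(MOM-oxy)phenol · 3 prenyl bromide · 4 2-prenyl-3,5-bis(MOM-oxy)phenol · 5 paraformaldehyde · 6 ring A salicylaldehyde · 7 4-hydroxybenzaldehyde · 8 4-hydroxy-3-prenylbenzaldehyde · 9 its MOM ether · 10 dichloromethyl-Bpin · 11 (E)-alkenyl-Bpin · 12 (E)-alkenyltrifluoroborate · 13 benzoic acid · 14 (E)-enol benzoate · 15 trimethyl orthoformate · 16 dimethyl acetal of 6 (not isolated) · 17 methoxy ortho-quinone methide (not isolated) · 18 cycloadduct · 19 flavan-3-ol · 20 3-O-TBS ether · 21 flavan-4-ol · 22 protected dihydroflavonol · 23 lespedezaflavanone C.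

## Analysis of the target

Lespedezaflavanone C (23) is a (2R,3R)-dihydroflavonol. Its chroman-4-one core has the oxygen heterocycle (ring C) fused to a phloroglucinol-type ring A (5,7-dihydroxy, 8-prenyl), with a 4-hydroxy-3-prenylphenyl ring B on C2 and a hydroxyl on C3. C2 and C3 are the only stereocentres; they are adjacent and trans, which is the thermodynamically preferred relation, so the relative configuration is forgiving while the absolute configuration is not. Both prenyl chains sit ortho to phenols: strong acid closes them to dimethylchromans, and hydrogenolysis, dihydroxylation and electrophilic oxidants are excluded. The α-hydroxy-β-aryloxy ketone opens in base by E1cB to a chalcone-type enolate, which costs C2 and C3, and it is easily dehydrogenated to the flavonol. Three things make the synthesis hard: placing a prenyl group at C8 and not C6, setting two contiguous oxygenated stereocentres without alkene-oxidising reagents, and bringing C4 to the ketone level beside two benzylic-allylic CH2 groups. The strategy rests on ring C: the O1–C2 and C3–C4 bonds flank C2–C3, and the other four ring atoms (O1, C8a, C4a, C4) are the heterodiene of an ortho-quinone methide of a ring A salicylaldehyde. C2=C3 is then an (E)-alkene carrying ring B and the C3 oxygen, so one [4+2] closes ring C, forms both bonds and both stereocentres, and delivers C4 already oxygenated.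

## Retrosynthetic reasoning

**23 ⇐ 22.** Only protecting groups are removed last. The three phenols are carried as MOM ethers, which survive base, organometallic and oxidative steps and fall under acid mild enough for ortho-prenyl phenols. The C3 hydroxyl is carried as a TBS ether that falls in the same operation, so no base meets the free α-hydroxy ketone.

**22 ⇐ 21 ⇐ 20.** The C4 carbonyl is traced to a C4 hydroxyl and that to a C4 methoxy group; no C–C bond is cut. C4 is a benzylic carbon supported by three oxygen donors (O1 through C8a, O5, O7), so methoxy-for-hydroxyl exchange needs only dilute acid. A mild alcohol oxidation then replaces any benzylic C–H oxidation, which the prenyl CH2 groups would not tolerate.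

**20 ⇐ 19 ⇐ 18.** The C3 oxygen changes its group from benzoate to silyl ether before C4 is unveiled. A C3 ester next to a C4 cation would participate, giving an acyloxonium ion and acyl migration from O3 to O4. An ester on the final ketone could only be cleaved with base. Two short steps remove both problems.

**18 ⇐ 6 + 14 + 15 (key disconnection).** The O1–C2 and C3–C4 bonds are cut. This is the only pair of ring C bonds whose scission splits the molecule into two aromatic halves of similar size, each already carrying its prenyl group, and whose formation creates both stereocentres. A cut at C2–C3 or O1–C8a would leave prenylation or oxidation-level work for after ring closure. Forward, aldehyde 6 and orthoformate 15 must give, through acetal 16, the methoxy ortho-quinone methide 17 under chiral Brønsted acid catalysis, and 17 must add to the (E)-alkene of 14. The addition has to place the aryl group on C2, translate E geometry into the 2,3-trans relation, and select one alkene face. An enol ester, not an enol ether, is needed so that the aryl group and not the oxygen directs the polarity of the alkene.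

**6 ⇐ 4 ⇐ 2 ⇐ 1.** The formyl carbon (C4) is cut from C4a and supplied by 5. In 4 only one position ortho to the free phenol is open, so a phenoxide-directed formylation cannot go astray. The C8 prenyl group is cut next; it comes from ortho C-alkylation of the phenoxide of 2 with 3. Phenol 2 comes from 1 by capping two of its three equivalent hydroxyls.

**14 ⇐ 12 ⇐ 11 ⇐ 9 ⇐ 8 ⇐ 7.** The enol ester C–O bond is cut to trifluoroborate 12 and acid 13. A copper-catalysed oxidative coupling keeps alkene geometry, whereas enolate O-acylation would give geometric mixtures. Trifluoroborate 12 comes from boronate 11, and 11 from aldehyde 9 by chromium-mediated, E-selective one-carbon homologation with 10. Aldehyde 9 is the MOM ether of 8, made from 7 and 3. MOM is chosen for ring B because the aryl group stays a strong donor and the ether tolerates the fluoride and methoxide steps.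

## Alternatives that were turned down

**Alternative 1:** Ring A is taken apart at C7–C8 and C4a–C8a, back to 3-ethoxycyclobut-2-en-1-one A1 and the silyl ynol ether triisopropyl[(5-methylhex-4-en-1-yn-1-yl)oxy]silane A2. On heating, the four-membered ring of A1 opens, the ketene function so formed adds across the alkyne of A2, and a second ring opening followed by 6π electrocyclisation and tautomerisation closes ring A as 5-ethoxy-2-prenyl-3-(triisopropylsilyloxy)phenol A3.
- For: the prenyl position and three differentiated oxygens of A3 follow from the mechanism. On this point it is stronger than steps 1 and 2 of the chosen route, which rely on statistical protection and ortho-selective phenoxide alkylation.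
- Against: the ring made is an arene that 1 already supplies. No bond of ring C and neither stereocentre is addressed, so formylation and a ring C construction still follow A3. The ethyl ether of A3 would sit at O5 and needs hard Lewis acids for cleavage, conditions that cyclise ortho-prenyl phenols. A2 itself takes several steps.
- Comparison: more steps, with the central problem postponed. The chosen route accepts modest selectivity in two cheap early steps and spends its strategic step where the stereocentres are.

**Alternative 2:** O1–C8a is cut by nucleophilic aromatic substitution and C2–C3 by aldol. The ketone 1-[2,6-difluoro-4-(methoxymethoxy)phenyl]-2-(methoxymethoxy)ethan-1-one A4 and aldehyde 9 give the anti aldol (2R,3R)-1-[2,6-difluoro-4-(methoxymethoxy)phenyl]-3-hydroxy-2-(methoxymethoxy)-3-[4-(methoxymethoxy)-3-prenylphenyl]propan-1-one A5. The alkoxide of A5 at the future C2 displaces one of the two equivalent ortho fluorides to give (2R,3R)-5-fluoro-3,7,4'-tris(methoxymethoxy)-3'-prenylflavanone A6.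
- For: the closure of A5 is a well-understood addition–elimination at a carbonyl-activated position with no regiochemical question, and the C2–O bond is not broken, so the aldol configuration is carried over. The ring closure has firmer precedent than the cycloaddition.
- Against: A6 has fluorine where 23 has the 5-hydroxyl and hydrogen where it has the C8 prenyl group. A second fluoride displacement on a ring deactivated by alkoxy donors needs base, which opens β-aryloxy ketones by E1cB and epimerises C3. C8-selective prenylation then competes with the equally activated C6. The enolate of an α-alkoxy ketone such as A4 favours syn adducts, so anti- and enantioselective formation of A5 is not assured, and A5 can revert by retro-aldol under the basic closure.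
- Comparison: several steps of late aromatic chemistry on the base-sensitive core. In the chosen plan every substituent is in place before ring C forms.

**Alternative 3:** Ring A is cut at C8–C8a and C4a–C5, back to the bromo dihydropyranone (2R,3R)-5-bromo-2-[4-(tert-butyldimethylsilyloxy)-3-prenylphenyl]-4-oxo-3,4-dihydro-2H-pyran-3-yl benzoate A7 and the diene 1-methoxy-7-methyl-1,3-bis(trimethylsilyloxy)octa-1,3,6-triene A8. The prenyl-bearing terminus of A8 attacks C8a of A7, the ketene acetal carbon of A8 bonds to C4a, and loss of the bromide, methoxy and silyloxy groups aromatises ring A to 3-O-benzoyl-4'-O-TBS lespedezaflavanone C A9.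
- For: the latest possible convergence. A9 is two deprotections from 23, a shorter endgame than the five steps of the chosen route. Ring A arrives with free phenols and a prenyl position fixed by A8.
- Against: C8a of A7 is the oxygen-bearing β-carbon of a vinylogous ester, a weak acceptor, and C4a becomes quaternary. A diene such as A8, with a substituted terminus, is less reactive than its parent and geometrically mixed. The Lewis acid or heat required meets a C2–O bond that is benzylic to a para-silyloxyphenyl group, and an enolisable C3 bearing an ester. The stereocentres of A7, made beforehand in a separate multi-step asymmetric sequence, must therefore survive the harshest step. Prenyl at C8 and not C6 rests on the polarity of A8 alone.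
- Comparison: the chosen plan makes the stereocentres in the convergent step and exposes them afterwards only to mild reagents, at the price of a longer endgame.

Key step: step 9

## Assumptions

- The sense of asymmetric induction of the chiral phosphoric acid in step 9 cannot be derived from structure alone. The enantiomer of the acid leading to the (2R) series is to be chosen by trial.
- C4 of 18–20 is drawn 4R (2,4-cis, from an E-configured diene and an aryl-endo approach). C4 becomes a carbonyl carbon in step 13, so its epimer serves equally and a C4 mixture is carried on.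

## Route

Step 1
Reactants: 1 phloroglucinol
Product: 2 3,5-bis(methoxymethoxy)phenol
Conditions: MOMCl (2.0 equiv), iPr2NEt, DMF, 0 °C → rt; chromatography
Reagents that add atoms: chloromethyl methyl ether, COCCl
Why: O-alkylation of phenoxide by an α-chloro ether (Williamson type); two of the three equivalent hydroxyls are capped by stoichiometry, and the mono- and tris-ethers should be separable and recyclable.

Step 2
Reactants: 2 3,5-bis(methoxymethoxy)phenol; 3 prenyl bromide
Product: 4 3,5-bis(methoxymethoxy)-2-(3-methylbut-2-en-1-yl)phenol
Conditions: NaH, toluene, 0 °C; then 3, rt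
Reagents that add atoms: prenyl bromide 3, CC(C)=CCBr
Why: ortho C-alkylation of a sodium phenoxide in a non-coordinating solvent, where the contact ion pair shields oxygen and delivers the allylic halide to the neighbouring carbon; the two ortho carbons are equivalent, and the symmetric para isomer should be separable.

Step 3
Reactants: 4 3,5-bis(methoxymethoxy)-2-(3-methylbut-2-en-1-yl)phenol; 5 paraformaldehyde
Product: 6 2-hydroxy-4,6-bis(methoxymethoxy)-3-(3-methylbut-2-en-1-yl)benzaldehyde
Conditions: MgCl2, Et3N, (CH2O)n, THF, reflux
Reagents that add atoms: paraformaldehyde 5, C=O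
Why: Casnati–Skattebøl ortho-formylation: the magnesium phenoxide directs formaldehyde to the ortho carbon and a second formaldehyde oxidises the hydroxymethyl group by hydride transfer; only one ortho position is free, so the regiochemistry should be unambiguous.

Step 4
Reactants: 7 4-hydroxybenzaldehyde; 3 prenyl bromide
Product: 8 4-hydroxy-3-(3-methylbut-2-en-1-yl)benzaldehyde
Conditions: KOH (aq.), 3, rt; then dilute HCl
Reagents that add atoms: prenyl bromide 3, CC(C)=CCBr
Why: C-alkylation of a phenoxide in water, where hydrogen bonding shields oxygen; the para position is blocked, so the carbon nucleophile can only react ortho, and the O-prenyl ether should be separable.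

Step 5
Reactants: 8 4-hydroxy-3-(3-methylbut-2-en-1-yl)benzaldehyde
Product: 9 4-(methoxymethoxy)-3-(3-methylbut-2-en-1-yl)benzaldehyde
Conditions: MOMCl, iPr2NEt, CH2Cl2, 0 °C → rt
Reagents that add atoms: chloromethyl methyl ether, COCCl
Why: routine MOM protection of a phenol (O-alkylation).

Step 6
Reactants: 9 4-(methoxymethoxy)-3-(3-methylbut-2-en-1-yl)benzaldehyde; 10 2-(dichloromethyl)-4,4,5,5-tetramethyl-1,3,2-dioxaborolane
Product: 11 (E)-2-{2-[4-(methoxymethoxy)-3-(3-methylbut-2-en-1-yl)phenyl]ethenyl}-4,4,5,5-tetramethyl-1,3,2-dioxaborolane
Conditions: CrCl2 (excess), LiI, THF, rt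
Reagents that add atoms: 2-(dichloromethyl)-4,4,5,5-tetramethyl-1,3,2-dioxaborolane 10, ClC(Cl)B1OC(C)(C)C(C)(C)O1
Why: Takai–Utimoto olefination in its boron variant: a geminal dichromium species adds to the aldehyde and eliminates anti, which should give the (E)-alkenylboronate; the aryl MOM ether and the isolated prenyl alkene are inert to divalent chromium.

Step 7
Reactants: 11 (E)-alkenyl pinacol boronate
Product: 12 potassium (E)-trifluoro{2-[4-(methoxymethoxy)-3-(3-methylbut-2-en-1-yl)phenyl]ethenyl}borate
Conditions: KHF2 (aq.), MeOH, rt; precipitation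
Reagents that add atoms: potassium hydrogen difluoride KHF2, [K+].F.[F-]
Why: ligand exchange at boron from pinacolate to fluoride, giving the crystalline salt with retention of alkene geometry; an aryl MOM ether, unlike an aryl silyl ether, is stable to the fluoride.

Step 8
Reactants: 12 potassium (E)-alkenyltrifluoroborate; 13 benzoic acid
Product: 14 (E)-2-[4-(methoxymethoxy)-3-(3-methylbut-2-en-1-yl)phenyl]ethenyl benzoate
Conditions: 13 (excess), CuBr (10 mol %), DMAP (20 mol %), 4 Å MS, O2 (1 atm), CH2Cl2, rt
Reagents that add atoms: benzoic acid 13, O=C(O)c1ccccc1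
Why: copper-catalysed oxidative C–O coupling of an alkenyltrifluoroborate with a carboxylic acid (Chan–Lam–Evans type); transmetalation and reductive elimination at copper proceed with retention, so the E geometry of 12 should pass to the enol ester.

Step 9
Reactants: 6 2-hydroxy-4,6-bis(methoxymethoxy)-3-(3-methylbut-2-en-1-yl)benzaldehyde; 14 (E)-enol benzoate; 15 trimethyl orthoformate
Product: 18 (2R,3S,4R)-4-methoxy-5,7-bis(methoxymethoxy)-2-[4-(methoxymethoxy)-3-prenylphenyl]-8-prenylchroman-3-yl benzoate, via dimethyl acetal 16 (not isolated), via methoxy ortho-quinone methide 17 (not isolated)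
Conditions: 14 (1.5 equiv), 15 (1.5 equiv), 3,3'-bis(2,4,6-triisopropylphenyl)-1,1'-binaphthyl-2,2'-diyl hydrogen phosphate (10 mol %; enantiomer chosen for the (2R) product), 5 Å MS, toluene, −20 °C → rt
Reagents that add atoms: trimethyl orthoformate 15, COC(OC)OC
Why: Proposed new method: the phosphoric acid converts 6 and 15 into acetal 16, which loses methanol to the 1-methoxy ortho-quinone methide 17 (equivalently its O-protonated oxocarbenium form), held as a hydrogen-bonded ion pair by the chiral phosphate, and 17 should then add to the electron-rich alkene of 14 in an inverse-demand hetero-Diels–Alder reaction. The closest known reaction type is the acid-promoted three-component [4+2] of salicylaldehydes, orthoformates and styrenes or enol ethers to 4-alkoxychromans, together with chiral phosphoric acid control of ortho-quinone methide cycloadditions; an arylacetaldehyde enol ester has not been shown as the 2π partner. Ring C closes as the six-membered ring of a concerted, asynchronous, suprafacial [4+2] in which the C4–C3 bond leads and O1–C2 follows; in the stepwise limit the phenol oxygen closes the same six-membered ring by 6-exo-trig capture of the para-alkoxybenzyl cation in its quinoid form. C3 is set by the alkene face that the phosphate-bound heterodiene reaches, that is by the catalyst; C2 follows from the E geometry of 14 (aryl and benzoyloxy trans) and is also the diequatorial outcome should closure be stepwise; C4 follows from the E-configured diene and an aryl-endo approach but is erased in step 13, so it needs no control. The step needs regioselectivity (aryl on C2, benzoyloxy on C3), which rests on the para-MOM-oxyphenyl group stabilising positive charge at C2 far better than an acyloxy oxygen whose lone pair is engaged by the ester carbonyl. It also needs chemoselectivity over the two isolated prenyl alkenes, which rests on the conjugated, donor-substituted styrene being the better nucleophile and being used in excess, while the molecular sieves remove methanol that would otherwise cleave the enol ester.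

Step 10
Reactants: 18 cycloadduct
Product: 19 (2R,3S,4R)-4-methoxy-5,7-bis(methoxymethoxy)-2-[4-(methoxymethoxy)-3-prenylphenyl]-8-prenylchroman-3-ol
Conditions: NaOMe (0.2 equiv), MeOH/THF, rt → 40 °C
Reagents that add atoms: none
Why: Zemplén-type transesterification of the benzoate; at this stage there is no carbonyl in ring C, so no enolisable centre or E1cB pathway exists and the MOM ethers and the C4 methyl ether are inert to methoxide.

Step 11
Reactants: 19 flavan-3-ol
Product: 20 tert-butyl{[(2R,3S,4R)-4-methoxy-5,7-bis(methoxymethoxy)-2-[4-(methoxymethoxy)-3-prenylphenyl]-8-prenylchroman-3-yl]oxy}dimethylsilane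
Conditions: TBSCl, imidazole, DMF, rt → 40 °C
Reagents that add atoms: tert-butyldimethylsilyl chloride, CC(C)(C)[Si](C)(C)Cl
Why: silylation of a secondary alcohol under basic conditions that leave the acid-labile C4 ether alone; the silyl ether cannot participate at C4 and is removable by acid at the end.

Step 12
Reactants: 20 3-O-TBS-4-methoxyflavan
Product: 21 (2R,3S,4RS)-3-(tert-butyldimethylsilyloxy)-5,7-bis(methoxymethoxy)-2-[4-(methoxymethoxy)-3-prenylphenyl]-8-prenylchroman-4-ol
Conditions: CSA (0.2 equiv), THF/H2O (4:1), 0.01 M, rt
Reagents that add atoms: water, O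
Why: acid-catalysed SN1 exchange at C4: the benzylic cation is stabilised by O1, O5 and O7 and should form under acid far too dilute to cleave aryl MOM ethers or a secondary TBS ether, and a large excess of water at high dilution captures it; C2 and C3 are not involved and the C4 epimers converge in step 13.

Step 13
Reactants: 21 flavan-4-ol
Product: 22 (2R,3R)-3-(tert-butyldimethylsilyloxy)-5,7-bis(methoxymethoxy)-2-[4-(methoxymethoxy)-3-prenylphenyl]-8-prenylchroman-4-one
Conditions: Dess–Martin periodinane, pyridine, CH2Cl2, 0 °C → rt
Reagents that add atoms: none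
Why: Dess–Martin oxidation of a secondary benzylic alcohol by ligand exchange at pentavalent iodine and intramolecular proton removal; it is non-basic and does not attack trisubstituted alkenes, so the prenyl groups and the now enolisable C3 centre should be untouched.

Step 14
Reactants: 22 protected dihydroflavonol
Product: 23 lespedezaflavanone C, (2R,3R)-3,5,7-trihydroxy-2-[4-hydroxy-3-(3-methylbut-2-en-1-yl)phenyl]-8-(3-methylbut-2-en-1-yl)chroman-4-one
Conditions: HCl (1.25 M in MeOH), 40 °C, monitored and stopped at full conversion
Reagents that add atoms: none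
Why: acid-catalysed transacetalisation of the three aryl MOM ethers and methanolysis of the secondary silyl ether in one operation; the trans-dihydroflavonol is stable to acid, and moderate acid strength and temperature are chosen to stay below the threshold for cyclisation of the ortho-prenyl phenols.

## Compound list

1 | phloroglucinol | Oc1cc(O)cc(O)c1 | starting material
2 | 3,5-bis(methoxymethoxy)phenol | COCOc1cc(O)cc(OCOC)c1 | intermediate
3 | prenyl bromide (1-bromo-3-methylbut-2-ene) | CC(C)=CCBr | starting material
4 | 3,5-bis(methoxymethoxy)-2-(3-methylbut-2-en-1-yl)phenol | CC(C)=CCc1c(O)cc(OCOC)cc1OCOC | intermediate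
5 | paraformaldehyde (formaldehyde source) | C=O | starting material
6 | 2-hydroxy-4,6-bis(methoxymethoxy)-3-(3-methylbut-2-en-1-yl)benzaldehyde | CC(C)=CCc1c(O)c(C=O)c(OCOC)cc1OCOC | intermediate
7 | 4-hydroxybenzaldehyde | O=Cc1ccc(O)cc1 | starting material
8 | 4-hydroxy-3-(3-methylbut-2-en-1-yl)benzaldehyde | CC(C)=CCc1cc(C=O)ccc1O | intermediate
9 | 4-(methoxymethoxy)-3-(3-methylbut-2-en-1-yl)benzaldehyde | CC(C)=CCc1cc(C=O)ccc1OCOC | intermediate
10 | 2-(dichloromethyl)-4,4,5,5-tetramethyl-1,3,2-dioxaborolane | ClC(Cl)B1OC(C)(C)C(C)(C)O1 | starting material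
11 | (E)-2-{2-[4-(methoxymethoxy)-3-(3-methylbut-2-en-1-yl)phenyl]ethenyl}-4,4,5,5-tetramethyl-1,3,2-dioxaborolane | CC(C)=CCc1cc(/C=C/B2OC(C)(C)C(C)(C)O2)ccc1OCOC | intermediate
12 | potassium (E)-trifluoro{2-[4-(methoxymethoxy)-3-(3-methylbut-2-en-1-yl)phenyl]ethenyl}borate | CC(C)=CCc1cc(/C=C/[B-](F)(F)F)ccc1OCOC.[K+] | intermediate
13 | benzoic acid | O=C(O)c1ccccc1 | starting material
14 | (E)-2-[4-(methoxymethoxy)-3-(3-methylbut-2-en-1-yl)phenyl]ethenyl benzoate | CC(C)=CCc1cc(/C=C/OC(=O)c2ccccc2)ccc1OCOC | intermediate
15 | trimethyl orthoformate | COC(OC)OC | starting material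
16 | 2-(dimethoxymethyl)-3,5-bis(methoxymethoxy)-6-(3-methylbut-2-en-1-yl)phenol (dimethyl acetal of 6; not isolated) | COC(OC)c1c(O)c(CC=C(C)C)c(OCOC)cc1OCOC | intermediate
17 | (E)-6-(methoxymethylidene)-3,5-bis(methoxymethoxy)-2-(3-methylbut-2-en-1-yl)cyclohexa-2,4-dien-1-one (methoxy ortho-quinone methide; not isolated) | CO/C=C1\C(OCOC)=CC(OCOC)=C(CC=C(C)C)C1=O | intermediate
18 | (2R,3S,4R)-4-methoxy-5,7-bis(methoxymethoxy)-2-[4-(methoxymethoxy)-3-prenylphenyl]-8-prenylchroman-3-yl benzoate (2,3-trans, 3,4-trans) | CC(C)=CCc1cc([C@H]2Oc3c(CC=C(C)C)c(OCOC)cc(OCOC)c3[C@@H](OC)[C@@H]2OC(=O)c4ccccc4)ccc1OCOC | intermediate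
19 | (2R,3S,4R)-4-methoxy-5,7-bis(methoxymethoxy)-2-[4-(methoxymethoxy)-3-prenylphenyl]-8-prenylchroman-3-ol | CC(C)=CCc1cc([C@H]2Oc3c(CC=C(C)C)c(OCOC)cc(OCOC)c3[C@@H](OC)[C@@H]2O)ccc1OCOC | intermediate
20 | tert-butyl{[(2R,3S,4R)-4-methoxy-5,7-bis(methoxymethoxy)-2-[4-(methoxymethoxy)-3-prenylphenyl]-8-prenylchroman-3-yl]oxy}dimethylsilane | CC(C)=CCc1cc([C@H]2Oc3c(CC=C(C)C)c(OCOC)cc(OCOC)c3[C@@H](OC)[C@@H]2O[Si](C)(C)C(C)(C)C)ccc1OCOC | intermediate
21 | (2R,3S,4RS)-3-(tert-butyldimethylsilyloxy)-5,7-bis(methoxymethoxy)-2-[4-(methoxymethoxy)-3-prenylphenyl]-8-prenylchroman-4-ol (both C4 epimers) | CC(C)=CCc1cc([C@H]2Oc3c(CC=C(C)C)c(OCOC)cc(OCOC)c3C(O)[C@@H]2O[Si](C)(C)C(C)(C)C)ccc1OCOC | intermediate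
22 | (2R,3R)-3-(tert-butyldimethylsilyloxy)-5,7-bis(methoxymethoxy)-2-[4-(methoxymethoxy)-3-prenylphenyl]-8-prenylchroman-4-one | CC(C)=CCc1cc([C@H]2Oc3c(CC=C(C)C)c(OCOC)cc(OCOC)c3C(=O)[C@@H]2O[Si](C)(C)C(C)(C)C)ccc1OCOC | intermediate
23 | lespedezaflavanone C, (2R,3R)-3,5,7-trihydroxy-2-[4-hydroxy-3-(3-methylbut-2-en-1-yl)phenyl]-8-(3-methylbut-2-en-1-yl)chroman-4-one | CC(C)=CCc1cc([C@H]2Oc3c(CC=C(C)C)c(O)cc(O)c3C(=O)[C@@H]2O)ccc1O | target

## Step count and least certain steps

Total: 14 steps. Longest linear sequence: 11 steps (7 → 8 → 9 → 11 → 12 → 14 → 18 → 19 → 20 → 21 → 22 → 23, steps 4–14); the ring A branch (steps 1–3) joins at step 9.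

**Step 9 (key step, proposed as a new method).** The doubly donor-stabilised quinone methide is a weak electrophile and the enol benzoate a weak nucleophile. Slow cycloaddition would let the quinone methide be consumed by self-condensation, by addition of phenol 6, or by reaction with prenyl alkenes. Regiochemistry could erode if acyloxy donation competes with the aryl group, placing the aryl on C3. Facial selectivity could be poor because the alkene offers the phosphate no hydrogen-bond handle. Acid and methanol could cleave the enol ester.

Fallback in known chemistry, setting out from 6 and 9 and returning at 23: ring C is built by the chalcone epoxide route. Aldehyde 6 is O-allylated (allyl bromide, K2CO3, DMF) to 2-(allyloxy)-4,6-bis(methoxymethoxy)-3-prenylbenzaldehyde F1. MeMgBr gives racemic 1-[2-(allyloxy)-4,6-bis(methoxymethoxy)-3-prenylphenyl]ethan-1-ol F2, and Dess–Martin oxidation gives 1-[2-(allyloxy)-4,6-bis(methoxymethoxy)-3-prenylphenyl]ethan-1-one F3. Claisen–Schmidt condensation of F3 with 9 (KOH, EtOH) gives (E)-1-[2-(allyloxy)-4,6-bis(methoxymethoxy)-3-prenylphenyl]-3-[4-(methoxymethoxy)-3-prenylphenyl]prop-2-en-1-one F4. Juliá–Colonna epoxidation (poly-L-leucine, urea–hydrogen peroxide, DBU, THF) attacks only the enone and gives [2-(allyloxy)-4,6-bis(methoxymethoxy)-3-prenylphenyl]{(2R,3S)-3-[4-(methoxymethoxy)-3-prenylphenyl]oxiran-2-yl}methanone F5. Zerovalent palladium (Pd(PPh3)4, morpholine) removes the allyl group to give [2-hydroxy-4,6-bis(methoxymethoxy)-3-prenylphenyl]{(2R,3S)-3-[4-(methoxymethoxy)-3-prenylphenyl]oxiran-2-yl}methanone F6, whose only free phenol is the one beside the prenyl group. Acid-catalysed (CSA, CH2Cl2) 6-endo opening of the epoxide at the benzylic carbon with inversion can therefore give only the 8-prenyl series, (2R,3R)-3-hydroxy-5,7-bis(methoxymethoxy)-2-[4-(methoxymethoxy)-3-prenylphenyl]-8-prenylchroman-4-one F7. F7 goes to 23 under the conditions of step 14.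

**Step 12.** The acid needed to ionise C4 may also begin to cleave MOM or silyl ethers. The C4 cation may be captured by the electron-rich C6 of a second molecule (oligomerisation by Friedel–Crafts alkylation) instead of by water, or it may lose the C3 proton (E1 elimination to a silyl enol ether), which would erase the C3 stereocentre.

Fallback, setting out from 20 and returning at 22; it makes no compound outside the list, entry F0: the hydrolysis is replaced by an oxidation. DDQ in CH2Cl2/pH 7 buffer abstracts hydride from C4, water adds to the methoxy-oxocarbenium ion, and the hemiketal collapses to ketone 22, so that steps 12 and 13 are merged and no free benzylic cation is exposed to acid.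

**Step 2.** Competing O-alkylation, para C-alkylation between the two MOM-oxy groups, and double alkylation may occur, because the phenoxide is ambident and all three ring positions are activated.

Fallback, setting out from 2 and returning at 4: phenol 2 is O-alkylated with 2-methylbut-3-yn-2-yl trifluoroacetate (CuCl2 cat., DBU, MeCN, 0 °C) to 1,3-bis(methoxymethoxy)-5-[(2-methylbut-3-yn-2-yl)oxy]benzene F8. Semi-hydrogenation over Pd/CaCO3 poisoned with Pb(OAc)2 (quinoline, H2) gives 1,3-bis(methoxymethoxy)-5-[(2-methylbut-3-en-2-yl)oxy]benzene F9. Heating F9 in toluene brings about the aromatic Claisen rearrangement, a [3,3] shift that can deliver the allyl unit, now a prenyl group, only to one of the two equivalent ortho carbons, giving 4.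

**Step 14.** Acid-catalysed cyclisation of either ortho-prenyl phenol onto its alkene (dimethylchroman formation) or addition of methanol to the prenyl alkenes may set in before the last MOM or silyl group has gone.

Fallback, setting out from 22 and returning at 23: protic acid is avoided. The MOM ethers are removed first by Lewis acid–thiol transacetalisation (ZnBr2, n-PrSH, CH2Cl2, 0 °C, minutes) to (2R,3R)-3-(tert-butyldimethylsilyloxy)-5,7-dihydroxy-2-(4-hydroxy-3-prenylphenyl)-8-prenylchroman-4-one F10. The silyl ether of F10 is then cleaved with buffered fluoride (HF·pyridine, THF, 0 °C) to give 23.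

## Further compounds

F1 | step 9 | 2-(allyloxy)-4,6-bis(methoxymethoxy)-3-(3-methylbut-2-en-1-yl)benzaldehyde | C=CCOc1c(CC=C(C)C)c(OCOC)cc(OCOC)c1C=O
F2 | step 9 | 1-[2-(allyloxy)-4,6-bis(methoxymethoxy)-3-(3-methylbut-2-en-1-yl)phenyl]ethan-1-ol (racemic) | C=CCOc1c(CC=C(C)C)c(OCOC)cc(OCOC)c1C(C)O
F3 | step 9 | 1-[2-(allyloxy)-4,6-bis(methoxymethoxy)-3-(3-methylbut-2-en-1-yl)phenyl]ethan-1-one | C=CCOc1c(CC=C(C)C)c(OCOC)cc(OCOC)c1C(C)=O
F4 | step 9 | (E)-1-[2-(allyloxy)-4,6-bis(methoxymethoxy)-3-prenylphenyl]-3-[4-(methoxymethoxy)-3-prenylphenyl]prop-2-en-1-one | C=CCOc1c(CC=C(C)C)c(OCOC)cc(OCOC)c1C(=O)/C=C/c2ccc(OCOC)c(CC=C(C)C)c2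
F5 | step 9 | [2-(allyloxy)-4,6-bis(methoxymethoxy)-3-prenylphenyl]{(2R,3S)-3-[4-(methoxymethoxy)-3-prenylphenyl]oxiran-2-yl}methanone | C=CCOc1c(CC=C(C)C)c(OCOC)cc(OCOC)c1C(=O)[C@@H]2O[C@H]2c3ccc(OCOC)c(CC=C(C)C)c3
F6 | step 9 | [2-hydroxy-4,6-bis(methoxymethoxy)-3-prenylphenyl]{(2R,3S)-3-[4-(methoxymethoxy)-3-prenylphenyl]oxiran-2-yl}methanone | Oc1c(CC=C(C)C)c(OCOC)cc(OCOC)c1C(=O)[C@@H]2O[C@H]2c3ccc(OCOC)c(CC=C(C)C)c3
F7 | step 9 | (2R,3R)-3-hydroxy-5,7-bis(methoxymethoxy)-2-[4-(methoxymethoxy)-3-prenylphenyl]-8-prenylchroman-4-one | CC(C)=CCc1cc([C@H]2Oc3c(CC=C(C)C)c(OCOC)cc(OCOC)c3C(=O)[C@@H]2O)ccc1OCOC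
F0 | step 12 | none | none
F8 | step 2 | 1,3-bis(methoxymethoxy)-5-[(2-methylbut-3-yn-2-yl)oxy]benzene | C#CC(C)(C)Oc1cc(OCOC)cc(OCOC)c1
F9 | step 2 | 1,3-bis(methoxymethoxy)-5-[(2-methylbut-3-en-2-yl)oxy]benzene | C=CC(C)(C)Oc1cc(OCOC)cc(OCOC)c1
F10 | step 14 | (2R,3R)-3-(tert-butyldimethylsilyloxy)-5,7-dihydroxy-2-(4-hydroxy-3-prenylphenyl)-8-prenylchroman-4-one | CC(C)=CCc1cc([C@H]2Oc3c(CC=C(C)C)c(O)cc(O)c3C(=O)[C@@H]2O[Si](C)(C)C(C)(C)C)ccc1O
A1 | alternative 1 | 3-ethoxycyclobut-2-en-1-one | CCOC1=CC(=O)C1
A2 | alternative 1 | triisopropyl[(5-methylhex-4-en-1-yn-1-yl)oxy]silane | CC(C)=CCC#CO[Si](C(C)C)(C(C)C)C(C)C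
A3 | alternative 1 | 5-ethoxy-2-prenyl-3-(triisopropylsilyloxy)phenol | CC(C)=CCc1c(O)cc(OCC)cc1O[Si](C(C)C)(C(C)C)C(C)C
A4 | alternative 2 | 1-[2,6-difluoro-4-(methoxymethoxy)phenyl]-2-(methoxymethoxy)ethan-1-one | COCOCC(=O)c1c(F)cc(OCOC)cc1F
A5 | alternative 2 | (2R,3R)-1-[2,6-difluoro-4-(methoxymethoxy)phenyl]-3-hydroxy-2-(methoxymethoxy)-3-[4-(methoxymethoxy)-3-prenylphenyl]propan-1-one | CC(C)=CCc1cc([C@@H](O)[C@@H](OCOC)C(=O)c2c(F)cc(OCOC)cc2F)ccc1OCOC
A6 | alternative 2 | (2R,3R)-5-fluoro-3,7,4'-tris(methoxymethoxy)-3'-prenylflavanone | CC(C)=CCc1cc([C@H]2Oc3cc(OCOC)cc(F)c3C(=O)[C@@H]2OCOC)ccc1OCOC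
A7 | alternative 3 | (2R,3R)-5-bromo-2-[4-(tert-butyldimethylsilyloxy)-3-prenylphenyl]-4-oxo-3,4-dihydro-2H-pyran-3-yl benzoate | CC(C)=CCc1cc([C@H]2OC=C(Br)C(=O)[C@@H]2OC(=O)c3ccccc3)ccc1O[Si](C)(C)C(C)(C)C
A8 | alternative 3 | 1-methoxy-7-methyl-1,3-bis(trimethylsilyloxy)octa-1,3,6-triene | COC(O[Si](C)(C)C)=CC(O[Si](C)(C)C)=CCC=C(C)C
A9 | alternative 3 | 3-O-benzoyl-4'-O-(tert-butyldimethylsilyl) lespedezaflavanone C | CC(C)=CCc1cc([C@H]2Oc3c(CC=C(C)C)c(O)cc(O)c3C(=O)[C@@H]2OC(=O)c4ccccc4)ccc1O[Si](C)(C)C(C)(C)C
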